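If target falls back to starting material many times within a run, its end value hangs on few numbers. Find those numbers first.

| setting | noon | spring | autumn | dusk | summer |
|---|---|---|---|---|---|
| starting material | 10 mM | 20 mM | 40 mM | 80 mM | 150 mM |
| partner | 36.0 mM | 36.0 mM | 36.0 mM | 36.0 mM | 36.0 mM |
| second substrate | 180 mM (in portions, 2) | 180 mM (in portions, 2) | 180 mM (in portions, 2) | 180 mM (in portions, 2) | 180 mM (in portions, 2) |
| time | 25 d | 25 d | 25 d | 25 d | 25 d |
| remark | the portions of second substrate follow each other after 6.0 h, the first at the start | the portions of second substrate follow each other after 6.0 h, the first at the start | the portions of second substrate follow each other after 6.0 h, the first at the start | the portions of second substrate follow each other after 6.0 h, the first at the start | the portions of second substrate follow each other after 6.0 h, the first at the start |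

    starting material + partner ⇌ target (K1 = 10 M⁻¹, k1 = 0.016 M⁻¹ min⁻¹)
    second substrate + partner ⇌ second product (K2 = 5.2 M⁻¹, k2 = 2.9 × 10⁻⁴ M⁻¹ min⁻¹)
    2 partner → homo dimer (k3 = 0.0011 M⁻¹ min⁻¹)
    partner → decomposed reagent (k4 = 3.7 × 10⁻⁵ min⁻¹)

- a doubled species enters its step squared and goes two at a time
- "hardly changes" means that all values lie within two and a half points (for a concentration: within two and a half percent of the largest)
- run time (noon): 25 d

- [target] at the end for noon, spring, autumn, dusk, summer, in this order
- how the row runs (rises all the way / falls, then rises / hardly changes / rises, then falls / falls all the way)

Take the rate constant of target formation first. Target falls back with a half-life of 0.301 d, whatever the partner does. The run lasts 25 d, so this step turns over 83.1 times. Halve the constant and 41.5 turnovers remain. It need not be known well, because the step stays at balance: a pre-equilibrium.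

Its equilibrium constant counts in full. Double it and the target about doubles.

The decomposition constant sits in an exponent, which comes to 1.33 over the run in my reckoning, so know it well.

The second binding turns over 2.90 times by the same count, so I take it as near balance. At balance the second substrate holds 0.936 parts of partner as second product per free part.

The portions come 6.0 h apart, far less than the run, so count them as one charge.

Dimerisation starts with a half-life of 8.77 d and slows as partner falls. I leave it out. I also let decomposition run on partner held as second product. These two errors pull opposite ways.

Now the number. Define the tie as the equilibrium constant of target formation times the partner charge, 0.360. Then reckon: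

target per starting material = tie × fraction of partner left free

fraction left free = exp(−decomposition constant × time) / (1 + 0.936) = 13.6 %

target per starting material = 4.91 %

My row runs from 0.491 mM for noon to 7.37 mM for summer, rising all the way.

The forecast gives 0.45 mM, 0.92 mM, 1.9 mM, 3.9 mM, 7.6 mM, and rises all the way: “With free partner nearly the same across runs, the final target is close to proportional to the starting material”. It stands lower than mine at noon and higher than mine in summer.

The flask gives 0.422 mM, 0.869 mM, 1.82 mM, 3.87 mM, 7.49 mM, and rises all the way. The noon flask ends with 12 % of its partner free and 96 % of its starting material unbound. Put these into the tie:

noon: 0.360 × 12 % × 96 % × 10 mM = 0.415 mM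

The noon flask holds 0.422 mM. The summer flask ends with 14 % of its partner free and 95 % of its starting material unbound:

summer: 0.360 × 14 % × 95 % × 150 mM = 7.42 mM

The summer flask holds 7.49 mM.

Its constants come from no measurement; what happens was integrated by code.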